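(The numbers in the tables are calculated on assumed constants; noise was put on by code.)

0.100 min⁻¹ is the number for you to carry: the turnover rate, meaning substrate used per minute for each catalyst charged. I read it from the autumn run, where substrate falls from 95.9% at 3.00 min to 93.4% at 8.00 min with 5 mol% of free catalyst, and each reading has a scatter of 0.3 percentage points.

in all of them: substrate 20 mM; free catalyst 5 mol%
- autumn: reagent 1.3 equiv; added ligand 1.7 mM; run made earlier
- flask: reagent 1.30 equiv; added ligand 0.87 mM; time 80 min

autumn run (percent of the substrate charged)

| time / min | product / % | substrate / % |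
|---|---|---|
| 1.00 | 0.4 | 97.8 |
| 3.00 | 0 | 95.9 |
| 5.00 | 2.0 | 94.3 |
| 8.00 | 2.8 | 93.4 |

(standard deviation of a reading: 0.3 percentage points)

- amount of product in the flask at 80 min, in percent of the substrate charged
- amount of substrate in the flask at 80 min, in percent of the substrate charged
- concentration of by-product at 80 min, in mM

Substrate is the limiting reagent, with [substrate] = 20 mM against [reagent] = 26.0 mM, so you write its balance: charged equals left plus product plus held elsewhere. On the fastest rung, the autumn flask has lost 2.20% of its substrate by 1.00 min. By 8.00 min the balance lacks 3.80%, and I hold that gap constant from there. Next, one turn of the catalyst takes 10.0 min at this pace, longer than the 8.00 min of the last autumn reading. On the slowest rung, emptying the flask at this pace takes 200 min, longer than the 80 min asked, so I extend the straight line. I leave the ligand change, 1.7 mM to 0.87 mM, out of the rate, and that is a guess.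

Over the remaining 72.0 min the pace removes 36.0%, which leaves 57.4% substrate. The balance then gives 38.8% product. If one by-product comes with each substrate used, again a guess, there is 8.52 mM of it.

The forecast gives 42% product, 52% substrate and 1.2 mM by-product. On the ligand it says “I guess about twice the rate”, and its substrate lies below my figure.

The flask gives 36.7% product, 59.6% substrate and 7.95 mM by-product.

    reagent + free catalyst → catalyst intermediate A (k = 1400 M⁻¹ min⁻¹)
    substrate + catalyst intermediate A ⇌ catalyst intermediate B (K = 1800 M⁻¹, k = 28.0 M⁻¹ min⁻¹)
    catalyst intermediate B → by-product + catalyst intermediate C (k = 0.640 min⁻¹)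
    catalyst intermediate C ⇌ catalyst intermediate D (K = 0.360, k = 69.0 min⁻¹)
    catalyst intermediate D → free catalyst + product (k = 0.650 min⁻¹)
    free catalyst → spent catalyst A (k = 7.40 × 10⁻⁶ min⁻¹)
    catalyst intermediate C → spent catalyst B (k = 0.00420 min⁻¹)
    free catalyst + added ligand ⇌ idle complex (K = 1700 M⁻¹, k = 110 M⁻¹ min⁻¹)

With half the autumn ligand, the product at the time of the last autumn reading stays at 2.93%, against 2.92% in the autumn run without the scatter. Over 80 min this flask's turnover rate comes to 0.101 min⁻¹ on average. In the neighbouring flask with 12 mol% of free catalyst, the carried rate reckons 96.0% of the substrate used. That flask used 82.5%, an average turnover rate of 0.0859 min⁻¹.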